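Locants: ring A = C1, C2, C3, C4, C5, C10 and ring B = C5, C6, C7, C8, C9, C10 of the decalin; C1 bears the benzylic carbon C1′, C4 the methyl C15, C7 the carbinol carbon C11, C10 the angular methyl C14.
Retrosynthetic cuts, in order: aryl C–CHO and O–CH3 bonds; C4–C15 (back to C4=CH2, then C4=O); C6–C7 together with C11–O (ring B); C10–C9 and C10–C14 (two conjugate additions to ring A enones); C5–C10 and C1–C2 (ring A by aldol condensation and Michael addition); C1′–aryl (Friedel–Crafts).
Forward: the arene is bought, the chain C1′–C1–C10 is set on it, ring A is closed in step 5, and ring B is closed last, in step 11, by 6-exo attack of a C6 vinyl radical on C7 with capture of the C11 radical by O2.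
Feature used: in ring B the vinylic C6–H is exocyclic to ring A and C7 carries the tertiary carbinol C11, so the C7=C11 olefin of a 4-methylpent-3-enyl chain on C10 is a latent C7(H)–C11(OH) and an iodomethylidene on C5 is a latent C6 radical.
Stereochemistry: C1′ from iminium catalysis (step 2), C1 from enamine catalysis matched with C1′ (step 4), C10 from addition anti to the C1 side chain (step 8), C7 from the chair-like radical transition state (step 11), C4 from equatorial hydrogen delivery opposite the axial C14 (step 13).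

Key step: step 11

Remark: in step 2 the phenol is taken to alkylate ortho to its hydroxyl group; a para-alkylated hydroxy aldehyde would give the same compound 6 in step 3.

Step 1
Reactants: 1 3-methylbutanal; 2 (triphenyl-λ5-phosphanylidene)acetaldehyde
Product: 3 (2E)-5-methylhex-2-enal
Conditions: PhMe, 80 °C
Reagents that add atoms: none
Why: A Wittig olefination with a stabilised ylide should give the (E)-enal, because the oxaphosphetane from a stabilised ylide collapses under thermodynamic control to the trans olefin.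

Step 2
Reactants: 3 (2E)-5-methylhex-2-enal; 4 3,5-dimethoxyphenol
Product: 5 (4S)-5,7-dimethoxy-4-(2-methylpropyl)-3,4-dihydro-2H-chromen-2-ol
Conditions: (R)-2-[diphenyl(trimethylsilyloxy)methyl]pyrrolidine (20 mol%), PhCO2H (20 mol%), PhMe, 0 °C
Reagents that add atoms: none
Why: Iminium-ion-catalysed Friedel–Crafts alkylation of the electron-rich phenol followed by hemiacetal closure should set C1′ as S, because the diphenyl(silyloxy)methyl group of the (R)-amine blocks one face of the (E)-iminium ion and the arene bonds to the Si face of the β-carbon.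

Step 3
Reactants: 5 (4S)-5,7-dimethoxy-4-(2-methylpropyl)-3,4-dihydro-2H-chromen-2-ol
Product: 6 (3S)-5-methyl-3-(2,4,6-trimethoxyphenyl)hexanal
Conditions: MeI, K2CO3, DMF, 25 °C
Reagents that add atoms: iodomethane CI
Why: Williamson O-methylation of the phenoxide that is present through ring–chain tautomerism of the lactol should drain the equilibrium to the open aldehyde, and C1′ is untouched because it is not enolisable.

Step 4
Reactants: 6 (3S)-5-methyl-3-(2,4,6-trimethoxyphenyl)hexanal; 7 but-3-en-2-one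
Product: 8 (2R)-2-[(1S)-3-methyl-1-(2,4,6-trimethoxyphenyl)butyl]-5-oxohexanal
Conditions: (R)-2-[diphenyl(trimethylsilyloxy)methyl]pyrrolidine (10 mol%), 4-nitrophenol (20 mol%), CH2Cl2, 4 °C
Reagents that add atoms: none
Why: Enamine-catalysed Michael addition to the enone should create C1 as R, since the (R)-amine leaves one face of the (E)-enamine open and the C1′ centre reinforces that face by holding its aryl group anti to the incoming acceptor with the C1′ hydrogen outside (matched double diastereoselection).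

Step 5
Reactants: 8 (2R)-2-[(1S)-3-methyl-1-(2,4,6-trimethoxyphenyl)butyl]-5-oxohexanal
Product: 9 (4S)-4-[(1S)-3-methyl-1-(2,4,6-trimethoxyphenyl)butyl]cyclohex-2-en-1-one
Conditions: TsOH·H2O (10 mol%), PhMe, 50 °C
Reagents that add atoms: none
Why: Acid-catalysed intramolecular aldol condensation of the methyl ketone enol onto the aldehyde, the only six-membered closure open to 8, should close ring A (C5–C10) and dehydrate to the enone under conditions mild enough to keep the C1 centre.

Step 6
Reactants: 9 (4S)-4-[(1S)-3-methyl-1-(2,4,6-trimethoxyphenyl)butyl]cyclohex-2-en-1-one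
Product: 10 trimethyl({(3R,4S)-3-methyl-4-[(1S)-3-methyl-1-(2,4,6-trimethoxyphenyl)butyl]cyclohex-1-en-1-yl}oxy)silane
Conditions: MeMgBr, CuBr·SMe2 (5 mol%), TMSCl, THF, −78 °C; Et3N quench
Reagents that add atoms: methylmagnesium bromide C[Mg]Br; chlorotrimethylsilane C[Si](C)(C)Cl
Why: Copper-catalysed conjugate addition accelerated by the silyl chloride should deliver the methyl group to C10 anti to the C1 side chain and trap the enolate regiospecifically as its silyl ether, the new C10 centre being only transient.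

Step 7
Reactants: 10 trimethyl({(3R,4S)-3-methyl-4-[(1S)-3-methyl-1-(2,4,6-trimethoxyphenyl)butyl]cyclohex-1-en-1-yl}oxy)silane
Product: 11 (4R)-3-methyl-4-[(1S)-3-methyl-1-(2,4,6-trimethoxyphenyl)butyl]cyclohex-2-en-1-one
Conditions: Pd(OAc)2 (10 mol%), O2 (1 atm), DMSO, 25 °C
Reagents that add atoms: none
Why: Saegusa–Ito oxidation of the regiodefined silyl enol ether through a palladium enolate and β-hydride elimination should restore the enone with the methyl group now on the olefinic C10, erasing the transient centre and leaving C1 untouched.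

Step 8
Reactants: 11 (4R)-3-methyl-4-[(1S)-3-methyl-1-(2,4,6-trimethoxyphenyl)butyl]cyclohex-2-en-1-one; 12 5-bromo-2-methylpent-2-ene
Product: 13 trimethyl({(3R,4R)-3-methyl-3-(4-methylpent-3-en-1-yl)-4-[(1S)-3-methyl-1-(2,4,6-trimethoxyphenyl)butyl]cyclohex-1-en-1-yl}oxy)silane
Conditions: Mg, THF (Grignard reagent from 12); CuBr·SMe2 (10 mol%), TMSCl, THF, −78 to −30 °C; Et3N quench
Reagents that add atoms: chlorotrimethylsilane C[Si](C)(C)Cl
Why: A second copper-catalysed, silyl-chloride-assisted conjugate addition should form the quaternary C10 centre by axial attack anti to the pseudoaxial C1 side chain of the 4-substituted 3-methylcyclohexenone, so that C9 ends trans and the angular methyl cis to that side chain.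

Step 9
Reactants: 13 trimethyl({(3R,4R)-3-methyl-3-(4-methylpent-3-en-1-yl)-4-[(1S)-3-methyl-1-(2,4,6-trimethoxyphenyl)butyl]cyclohex-1-en-1-yl}oxy)silane
Product: 15 (3R,4R)-2-(hydroxymethylidene)-3-methyl-3-(4-methylpent-3-en-1-yl)-4-[(1S)-3-methyl-1-(2,4,6-trimethoxyphenyl)butyl]cyclohexan-1-one, via lithium enolate 14 (not isolated)
Conditions: MeLi, THF, 0 °C; CF3CH2OCHO, −78 °C; aq. NH4Cl
Reagents that add atoms: 2,2,2-trifluoroethyl formate O=COCC(F)(F)F
Why: Cleavage of the silyl enol ether by methyllithium gives the regiodefined lithium enolate at C5, whose Claisen-type C-formylation with the activated formate should give the hydroxymethylidene ketone without creating a stereocenter.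

Step 10
Reactants: 15 (3R,4R)-2-(hydroxymethylidene)-3-methyl-3-(4-methylpent-3-en-1-yl)-4-[(1S)-3-methyl-1-(2,4,6-trimethoxyphenyl)butyl]cyclohexan-1-one
Product: 16 (3R,4R)-2-(iodomethylidene)-3-methyl-3-(4-methylpent-3-en-1-yl)-4-[(1S)-3-methyl-1-(2,4,6-trimethoxyphenyl)butyl]cyclohexan-1-one (E/Z mixture)
Conditions: PPh3, I2, Et3N, MeCN, 25 °C
Reagents that add atoms: iodine II
Why: Activation of the enol oxygen as an oxyphosphonium salt and addition–elimination by iodide, the vinylogous acyl substitution that turns β-dicarbonyl enols into β-iodo enones, should give the iodomethylidene ketone, whose E/Z ratio does not matter because the derived vinyl radical inverts rapidly.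

Step 11
Reactants: 16 (3R,4R)-2-(iodomethylidene)-3-methyl-3-(4-methylpent-3-en-1-yl)-4-[(1S)-3-methyl-1-(2,4,6-trimethoxyphenyl)butyl]cyclohexan-1-one
Product: 18 (4R,4aR,7S)-7-(2-hydroxypropan-2-yl)-4a-methyl-4-[(1S)-3-methyl-1-(2,4,6-trimethoxyphenyl)butyl]-3,4,4a,5,6,7-hexahydronaphthalen-1(2H)-one, via tertiary hydroperoxide 17 (not isolated)
Conditions: Bu3SnH (slow addition), Et3B (cat.), O2 (5% in N2, slow stream), PhMe, 0 °C; then PPh3
Reagents that add atoms: dioxygen O=O
Why: Proposed new method: iodine abstraction from 16 by the tributyltin radical gives a rapidly inverting σ-vinyl radical at C6 that adds to C7 of the trisubstituted C7=C11 olefin, and the resulting tertiary C11 radical is captured by O2 to a peroxyl radical that takes hydrogen from Bu3SnH and carries the chain, the hydroperoxide 17 then being reduced by PPh3. The closest known reaction types are the tin-hydride vinyl-radical cyclisation onto olefins and the aerobic tin-hydride oxygenative cyclisation of alkyl and aryl halides, which have not been combined on a β-iodo enone closing a six-membered ring. Ring B is closed in the 6-exo-trig mode, preferred over 7-endo because attack at C7 leaves the tertiary radical. C7 is set in a chair-like transition state in which the tether C9–C8 has to be equatorial on the ring A chair to reach C6, which makes the C10 methyl pseudoaxial on the forming ring, while the CMe2 terminus sits pseudoequatorial, so that C11 and C14 end cis (7S). The step needs ring closure to outrun capture of the vinyl radical by O2 or Bu3SnH and 1,5-hydrogen transfer from C8, which the equatorial tether held next to C6, the nucleophilic trisubstituted olefin and low stationary concentrations of stannane and oxygen should secure.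

Step 12
Reactants: 18 (4R,4aR,7S)-7-(2-hydroxypropan-2-yl)-4a-methyl-4-[(1S)-3-methyl-1-(2,4,6-trimethoxyphenyl)butyl]-3,4,4a,5,6,7-hexahydronaphthalen-1(2H)-one
Product: 19 2-{(2S,4aR,5R)-4a-methyl-8-methylidene-5-[(1S)-3-methyl-1-(2,4,6-trimethoxyphenyl)butyl]-2,3,4,4a,5,6,7,8-octahydronaphthalen-2-yl}propan-2-ol
Conditions: Cp2TiMe2 (3 equiv), PhMe–THF, 70 °C
Reagents that add atoms: bis(cyclopentadienyl)dimethyltitanium C[Ti](C)(C1C=CC=C1)C1C=CC=C1
Why: Wittig-type carbonyl methylenation by the titanium methylidene formed thermally from Cp2TiMe2 should convert C4=O into the methylidene under non-basic conditions, so that the γ-hydroxyalkyl enone is not exposed to a vinylogous retro-aldol cleavage and no centre is epimerised.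

Step 13
Reactants: 19 2-{(2S,4aR,5R)-4a-methyl-8-methylidene-5-[(1S)-3-methyl-1-(2,4,6-trimethoxyphenyl)butyl]-2,3,4,4a,5,6,7,8-octahydronaphthalen-2-yl}propan-2-ol
Product: 20 2-{(2S,4aR,5R,8R)-4a,8-dimethyl-5-[(1S)-3-methyl-1-(2,4,6-trimethoxyphenyl)butyl]-2,3,4,4a,5,6,7,8-octahydronaphthalen-2-yl}propan-2-ol
Conditions: 2-nitrobenzenesulfonohydrazide, Et3N, CH2Cl2, 25 °C
Reagents that add atoms: none
Why: Diimide reduction, a concerted syn transfer of H2 that prefers the least substituted double bond, should saturate only the exocyclic C4=CH2 bond and deliver hydrogen to C4 from the equatorial face opposite the syn-axial C10 methyl, so that the new methyl is axial and cis to C14 (4R in the locants of the plan).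

Step 14
Reactants: 20 2-{(2S,4aR,5R,8R)-4a,8-dimethyl-5-[(1S)-3-methyl-1-(2,4,6-trimethoxyphenyl)butyl]-2,3,4,4a,5,6,7,8-octahydronaphthalen-2-yl}propan-2-ol
Product: 22 5-{(1S)-1-[(1R,4R,6S,8aR)-6-(2-hydroxypropan-2-yl)-4,8a-dimethyl-1,2,3,4,6,7,8,8a-octahydronaphthalen-1-yl]-3-methylbutyl}-2,4,6-trimethoxybenzene-1,3-dicarbaldehyde, via lithium hemiaminalate 21 (not isolated)
Conditions: n-BuLi, TMEDA, THF, 0 °C; DMF (1 equiv), −78 °C; n-BuLi, 0 °C; DMF; aq. NH4Cl
Reagents that add atoms: N,N-dimethylformamide CN(C)C=O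
Why: Two successive directed ortho-metalations at the aryl positions flanked by two methoxy groups, each quenched with DMF, should install both formyl groups in one flask, the first being masked as its lithium α-amino alkoxide during the second lithiation, and no stereocenter is affected.

Step 15
Reactants: 22 5-{(1S)-1-[(1R,4R,6S,8aR)-6-(2-hydroxypropan-2-yl)-4,8a-dimethyl-1,2,3,4,6,7,8,8a-octahydronaphthalen-1-yl]-3-methylbutyl}-2,4,6-trimethoxybenzene-1,3-dicarbaldehyde
Product: 23 5-{(1S)-1-[(1R,4R,6S,8aR)-6-(2-hydroxypropan-2-yl)-4,8a-dimethyl-1,2,3,4,6,7,8,8a-octahydronaphthalen-1-yl]-3-methylbutyl}-2,4,6-trihydroxybenzene-1,3-dicarbaldehyde (CNP0108656.4)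
Conditions: NaSEt (excess), DMF, 100 °C; dilute HCl work-up
Reagents that add atoms: none
Why: Thiolate SN2 demethylation of the three aryl methyl ethers, each activated by an ortho or para formyl group, should free the phloroglucinol under basic conditions that spare the tertiary alcohol and the trisubstituted olefin.

Compound list
1 | 3-methylbutanal | CC(C)CC=O | starting material
2 | (triphenyl-λ5-phosphanylidene)acetaldehyde | O=CC=P(c1ccccc1)(c1ccccc1)c1ccccc1 | starting material
3 | (2E)-5-methylhex-2-enal | CC(C)C/C=C/C=O | intermediate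
4 | 3,5-dimethoxyphenol | COc1cc(O)cc(OC)c1 | starting material
5 | (4S)-5,7-dimethoxy-4-(2-methylpropyl)-3,4-dihydro-2H-chromen-2-ol (lactol, both C2 epimers) | CC(C)C[C@H]1CC(O)Oc2cc(OC)cc(OC)c21 | intermediate
6 | (3S)-5-methyl-3-(2,4,6-trimethoxyphenyl)hexanal | CC(C)C[C@H](c1c(OC)cc(OC)cc1OC)CC=O | intermediate
7 | but-3-en-2-one | CC(=O)C=C | starting material
8 | (2R)-2-[(1S)-3-methyl-1-(2,4,6-trimethoxyphenyl)butyl]-5-oxohexanal | CC(C)C[C@H](c1c(OC)cc(OC)cc1OC)[C@H](C=O)CCC(C)=O | intermediate
9 | (4S)-4-[(1S)-3-methyl-1-(2,4,6-trimethoxyphenyl)butyl]cyclohex-2-en-1-one | CC(C)C[C@H](c1c(OC)cc(OC)cc1OC)[C@H]1CCC(=O)C=C1 | intermediate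
10 | trimethyl({(3R,4S)-3-methyl-4-[(1S)-3-methyl-1-(2,4,6-trimethoxyphenyl)butyl]cyclohex-1-en-1-yl}oxy)silane (ring methyl trans to the side chain) | CC(C)C[C@H](c1c(OC)cc(OC)cc1OC)[C@H]1CCC(O[Si](C)(C)C)=C[C@@H]1C | intermediate
11 | (4R)-3-methyl-4-[(1S)-3-methyl-1-(2,4,6-trimethoxyphenyl)butyl]cyclohex-2-en-1-one | CC(C)C[C@H](c1c(OC)cc(OC)cc1OC)[C@H]1CCC(=O)C=C1C | intermediate
12 | 5-bromo-2-methylpent-2-ene | CC(C)=CCCBr | starting material
13 | trimethyl({(3R,4R)-3-methyl-3-(4-methylpent-3-en-1-yl)-4-[(1S)-3-methyl-1-(2,4,6-trimethoxyphenyl)butyl]cyclohex-1-en-1-yl}oxy)silane (pentenyl chain trans to the side chain) | CC(C)C[C@H](c1c(OC)cc(OC)cc1OC)[C@H]1CCC(O[Si](C)(C)C)=C[C@]1(C)CCC=C(C)C | intermediate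
14 | lithium (3R,4R)-3-methyl-3-(4-methylpent-3-en-1-yl)-4-[(1S)-3-methyl-1-(2,4,6-trimethoxyphenyl)butyl]cyclohex-1-en-1-olate | CC(C)C[C@H](c1c(OC)cc(OC)cc1OC)[C@H]1CCC([O-])=C[C@]1(C)CCC=C(C)C.[Li+] | intermediate
15 | (3R,4R)-2-(hydroxymethylidene)-3-methyl-3-(4-methylpent-3-en-1-yl)-4-[(1S)-3-methyl-1-(2,4,6-trimethoxyphenyl)butyl]cyclohexan-1-one | CC(C)C[C@H](c1c(OC)cc(OC)cc1OC)[C@H]1CCC(=O)C(=CO)[C@]1(C)CCC=C(C)C | intermediate
16 | (3R,4R)-2-(iodomethylidene)-3-methyl-3-(4-methylpent-3-en-1-yl)-4-[(1S)-3-methyl-1-(2,4,6-trimethoxyphenyl)butyl]cyclohexan-1-one (E/Z mixture) | CC(C)C[C@H](c1c(OC)cc(OC)cc1OC)[C@H]1CCC(=O)C(=CI)[C@]1(C)CCC=C(C)C | intermediate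
17 | (4R,4aR,7S)-7-(2-hydroperoxypropan-2-yl)-4a-methyl-4-[(1S)-3-methyl-1-(2,4,6-trimethoxyphenyl)butyl]-3,4,4a,5,6,7-hexahydronaphthalen-1(2H)-one | CC(C)C[C@H](c1c(OC)cc(OC)cc1OC)[C@H]1CCC(=O)C2=C[C@@H](C(C)(C)OO)CC[C@@]21C | intermediate
18 | (4R,4aR,7S)-7-(2-hydroxypropan-2-yl)-4a-methyl-4-[(1S)-3-methyl-1-(2,4,6-trimethoxyphenyl)butyl]-3,4,4a,5,6,7-hexahydronaphthalen-1(2H)-one | CC(C)C[C@H](c1c(OC)cc(OC)cc1OC)[C@H]1CCC(=O)C2=C[C@@H](C(C)(C)O)CC[C@@]21C | intermediate
19 | 2-{(2S,4aR,5R)-4a-methyl-8-methylidene-5-[(1S)-3-methyl-1-(2,4,6-trimethoxyphenyl)butyl]-2,3,4,4a,5,6,7,8-octahydronaphthalen-2-yl}propan-2-ol | CC(C)C[C@H](c1c(OC)cc(OC)cc1OC)[C@H]1CCC(=C)C2=C[C@@H](C(C)(C)O)CC[C@@]21C | intermediate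
20 | 2-{(2S,4aR,5R,8R)-4a,8-dimethyl-5-[(1S)-3-methyl-1-(2,4,6-trimethoxyphenyl)butyl]-2,3,4,4a,5,6,7,8-octahydronaphthalen-2-yl}propan-2-ol | CC(C)C[C@H](c1c(OC)cc(OC)cc1OC)[C@H]1CC[C@@H](C)C2=C[C@@H](C(C)(C)O)CC[C@@]21C | intermediate
21 | dilithium salt of the mono-adduct of 20 with DMF (aryl CH(O–)NMe2 at one free ring position, tertiary alkoxide at C11) | [Li+].[Li+].CC(C)C[C@H](c1c(OC)cc(OC)c(C([O-])N(C)C)c1OC)[C@H]1CC[C@@H](C)C2=C[C@@H](C(C)(C)[O-])CC[C@@]21C | intermediate
22 | 5-{(1S)-1-[(1R,4R,6S,8aR)-6-(2-hydroxypropan-2-yl)-4,8a-dimethyl-1,2,3,4,6,7,8,8a-octahydronaphthalen-1-yl]-3-methylbutyl}-2,4,6-trimethoxybenzene-1,3-dicarbaldehyde | CC(C)C[C@H](c1c(OC)c(C=O)c(OC)c(C=O)c1OC)[C@H]1CC[C@@H](C)C2=C[C@@H](C(C)(C)O)CC[C@@]21C | intermediate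
23 | 5-{(1S)-1-[(1R,4R,6S,8aR)-6-(2-hydroxypropan-2-yl)-4,8a-dimethyl-1,2,3,4,6,7,8,8a-octahydronaphthalen-1-yl]-3-methylbutyl}-2,4,6-trihydroxybenzene-1,3-dicarbaldehyde | CC(C)C[C@H](c1c(O)c(C=O)c(O)c(C=O)c1O)[C@H]1CC[C@@H](C)C2=C[C@@H](C(C)(C)O)CC[C@@]21C | target

Total step count: 15. Longest linear sequence: 15 steps (1 to 23; the route is fully linear, all other inputs being purchased).

Steps most likely to fail

Step 11 (the labelled step). The ring closure may lose to capture of the vinyl radical by oxygen or stannane before it cyclises, or to 1,5-hydrogen transfer from the allylic C8–H. Fallback: from 16, a palladium-catalysed 6-exo Heck cyclisation (Pd(OAc)2, PPh3, K2CO3, MeCN, 80 °C; the two β-iodo enone isomers interconvert under the conditions) should give, by syn insertion into C7=C11 and β-hydride elimination from a methyl group, the isopropenyl enone F1. Its 1,1-disubstituted olefin is then hydrated in the Markovnikov sense by oxymercuration (Hg(OAc)2, THF–H2O) and brief NaBH4/NaOH demercuration at 0 °C, which returns to 18.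

Step 8. Conjugate addition at the crowded, fully substituted β-carbon may be too slow, so that 1,2-addition or enolisation of the enone takes over. Fallback: from 11, the smaller sp2 nucleophile vinylmagnesium bromide is added under the same CuBr·SMe2/TMSCl catalysis to give the vinyl silyl enol ether F2. Chemoselective hydroboration of the vinyl group with 9-BBN gives the alkylborane F3, and a B-alkyl Suzuki–Miyaura coupling with 1-bromo-2-methylprop-1-ene (Pd(dppf)Cl2, anhydrous K3PO4, DMF, 50 °C) builds the 4-methylpent-3-enyl chain and rejoins the route at 13.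

Step 14. The second lithiation may stay incomplete, or butyllithium may attack the masked first formyl group. Fallback: from 20, electrophilic bromination of the two free aryl positions with N-bromosuccinimide (2 equiv, MeCN, 0 °C) gives the dibromide F4. Bromine–lithium exchange with t-BuLi (THF, −78 °C) and quenching with DMF then gives 22.

Further compounds
F1 | step 11 | (4R,4aR,7S)-4a-methyl-4-[(1S)-3-methyl-1-(2,4,6-trimethoxyphenyl)butyl]-7-(prop-1-en-2-yl)-3,4,4a,5,6,7-hexahydronaphthalen-1(2H)-one | CC(C)C[C@H](c1c(OC)cc(OC)cc1OC)[C@H]1CCC(=O)C2=C[C@@H](C(C)=C)CC[C@@]21C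
F2 | step 8 | ({3-ethenyl-3-methyl-4-[(1S)-3-methyl-1-(2,4,6-trimethoxyphenyl)butyl]cyclohex-1-en-1-yl}oxy)trimethylsilane (vinyl trans to the side chain, ring centres as in 13) | CC(C)C[C@H](c1c(OC)cc(OC)cc1OC)[C@H]1CCC(O[Si](C)(C)C)=C[C@]1(C)C=C
F3 | step 8 | 9-(2-{1-methyl-6-[(1S)-3-methyl-1-(2,4,6-trimethoxyphenyl)butyl]-3-(trimethylsilyloxy)cyclohex-2-en-1-yl}ethyl)-9-borabicyclo[3.3.1]nonane (ring centres as in 13) | CC(C)C[C@H](c1c(OC)cc(OC)cc1OC)[C@H]1CCC(O[Si](C)(C)C)=C[C@]1(C)CCB1C2CCCC1CCC2
F4 | step 14 | 2-{(2S,4aR,5R,8R)-5-[(1S)-1-(3,5-dibromo-2,4,6-trimethoxyphenyl)-3-methylbutyl]-4a,8-dimethyl-2,3,4,4a,5,6,7,8-octahydronaphthalen-2-yl}propan-2-ol | CC(C)C[C@H](c1c(OC)c(Br)c(OC)c(Br)c1OC)[C@H]1CC[C@@H](C)C2=C[C@@H](C(C)(C)O)CC[C@@]21C
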